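## The problem

Target 24 is a 7-methoxy-2,2-dimethyl-2H-chromene (ring A the benzene ring, ring B the pyran ring) whose C6 carries a CH(CH3)O carbon. The oxygen of that carbon is the ether oxygen of a trisubstituted enol ether, O–CH=C(Ar)CH2OH, in which Ar (ring C) is 2-hydroxy-4-methylphenyl. No ring is joined to another through a stereocentre inside a ring; the task is to link two aromatic fragments through an acyclic C–O–C=C chain. There are two stereo-elements: the S carbinol carbon and the Z alkene (ether oxygen and CH2OH on the same side). The ether oxygen separates them, so neither can direct the other and each needs its own reagent-based control. The benzylic C–O bond lies para to the ring oxygen O1 and ortho to the C7 methoxy group, so traces of acid ionise it, with racemisation or elimination. The enol ether is likewise acid-labile and would be trapped by the ortho phenol of ring C. The C3=C4 alkene of ring B is an electron-rich styrene that reacts with electrophilic halogen and boranes, and C8–H, flanked by two oxygens, invites lithiation. The feature that opens the route is that the stereocentre is an sp3 carbon bearing H, CH3 and O and bonded directly to the sp2 carbon C6 of ring A. This is the array produced when the carbanion carbon of a lithiated ethyl carbamate is inserted into an aryl C–B bond and boron is then exchanged for oxygen.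

## Retrosynthesis

The two O–Si bonds are cut first. Target 24 is traced to its bis(triisopropylsilyl) ether 23, so that the phenol and the primary alcohol are released together by fluoride, the only deprotection that the acid-labile benzylic enol ether tolerates. 23 has the full skeleton and both stereo-elements; the last step only has to be non-acidic.

The vinyl C–O bond of 23 is cut next, giving alcohol 14 and (Z)-vinyl iodide 22. Cutting the benzylic C–O bond instead would need substitution at a carbon that ionises at once and would lose the configuration. Building the alkene after etherification, by deprotonating an allyl ether of 14 with an alkyllithium, would expose C8–H and the benzylic ether to lithiation and Wittig shifts. Equilibrating methods were also set aside, because the required geometry cannot be relied on under thermodynamic control. The copper-catalysed coupling of a vinyl iodide with an alcohol keeps both the alkene geometry and the carbinol configuration. The forward step must join a hindered secondary alkoxide to a trisubstituted vinyl iodide under carbonate base. The two partners are of similar size, so the route becomes convergent.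

Vinyl iodide 22 is traced through diol 21 and methoxymethyl ether 20 to aryl bromide 16 and prop-2-yn-1-ol 17. The bonds cut are the ring C–C2 bond and the C3–I bond, formed together by anti-carbomagnesiation of 17 with Grignard reagent 18 and iodinolysis of the chelated alkenylmagnesium 19. The five-membered magnesium chelate puts iodine cis to CH2O, so the Z geometry is fixed on a small achiral fragment where it can be checked before the coupling. The methoxymethyl group is chosen for the Grignard stage and is exchanged for silyl (20 to 21 to 22) while acid is still harmless. 16 comes from commercial 2-bromo-5-methylphenol 15 in one step.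

The C–O bond at the stereocentre of 14 is traced to the C–B bond of boronate 13. Oxidation of a boronic ester goes with retention under alkaline conditions, so the labile alcohol is released only when it is needed.

The key cut is the C6–CH bond of 13, giving aryl boronate 7 and ethyl carbamate 10. The neighbouring cut at C–CH3 (methyl addition to an aldehyde) makes the selectivity depend on the electron-rich ring. The cut at C–O (ketone reduction) does the same. The C6–CH cut places the enantio-determining event on the small carbamate, and the stereocentre appears as a non-ionisable C–B centre under basic conditions. The forward reaction needs a single, stereospecific insertion into the hindered ortho-methoxy aryl boronate.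

Boronate 7 is traced to bromide 5 (C–B from C–Br, with diboron 6), and 5 to 4-bromo-3-methoxyphenol 1 and 3-methylbut-2-enal 2. Ring B is closed on the brominated phenol because brominating a preformed chromene would attack the C3=C4 alkene. The forward condensation must take place at the ortho position para to the methoxy group, through intermediates 3 and 4.

Carbamate 10 is cut at the acyl C–O bond to ethanol 8 and carbamoyl chloride 9.

## Roads not taken

Alternative 1: The cut removes ring A altogether; its four ring C–C bonds would be made in a Danheiser benzannulation. Irradiation of (S)-5-(tert-butyldimethylsilyloxy)-4-diazohex-1-en-3-one A2 with methoxyacetylene A3, then heating, would bring about Wolff rearrangement to a vinylketene, [2+2] cycloaddition, four-electron ring opening and six-electron closure to (S)-4-[1-(tert-butyldimethylsilyloxy)ethyl]-3-methoxyphenol A1. Its merit is that the stereocentre comes from lactic acid, with no chiral reagent and no cryogenic organolithium, and that the substitution pattern of ring A is fixed by the annulation. In this respect it is better than the chosen plan. Its weak points lie in the structure of A1. The phenol oxygen is para to the CH(CH3)O carbon, so the heat needed for the electrocyclic steps invites loss of silanol to a para-quinone methide, and the configuration with it. Ring B would still have to be annulated onto A1 under conditions that this ionisable benzylic ether tolerates poorly. A2 and the volatile A3 each cost several steps. The chosen plan sets against the chiral-pool advantage a purchasable ring A, a much shorter sequence, and a stereocentre that stays a C–B bond until ring B is complete.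

Alternative 2: The cut is the bond between the ring C-bearing alkene carbon and the CH2OH carbon. The (Z)-enol triflate A5 and (tributylstannyl)methanol A6 would be coupled with Pd(PPh3)4 and LiCl to give the phenol tert-butyldimethylsilyl ether of the target, A4, with retention of geometry. Its merits are a neutral late C–C coupling and a hydroxymethyl group that arrives unprotected, so one silyl group is saved; in protecting-group economy it is better than the chosen plan. Geometry control is of the same kind in both plans, a five-membered metal chelate. The weak points are these: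
- The plan does not create the carbinol stereocentre, which must be borrowed from elsewhere.
- The chelated enolate that leads to A5 must form with one geometry on the complete, sensitive skeleton, where an isomer could be removed only at the cost of advanced material.
- Transfer of an sp3 carbon from tin is slow and competes with butyl transfer.
- Tin is used in stoichiometric amount.

The chosen plan sets against it that the chelation event (19) takes place on a cheap achiral fragment before the halves meet, that the union is a single catalytic C–O coupling, and that no tin is needed.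

Alternative 3: The cut is the C–CH3 bond at the carbinol carbon. Dimethylzinc A9 would add to 7-methoxy-2,2-dimethyl-2H-chromene-6-carbaldehyde A8 under catalysis by a camphor-derived β-amino alcohol to give (S)-1-(7-methoxy-2,2-dimethyl-2H-chromen-6-yl)ethanol A7, which is the same compound as 14. It is catalytic in chiral material, needs no cryogenic step, and should reach this alcohol in fewer steps than steps 1 to 5 of the chosen plan; this advantage is real. Its weak points are electronic. A9 is the least reactive dialkylzinc, and the formyl group of A8 is deactivated by the para ring oxygen and the ortho methoxy group. That methoxy group also offers zinc a second binding site that can open a less selective chelated pathway. The enantioselectivity therefore depends on the substrate, and the labile alcohol is formed in the presence of Lewis-acidic zinc. The chosen plan is longer and uses a stoichiometric diamine. It sets against this an enantio-determining deprotonation of a small carbamate that does not depend on ring A, a stereospecific transfer, and a stable boronate 13 that can be purified before the alcohol is released.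

Key step: step 4

Assumption: (+)-sparteine is taken as purchasable; the synthetic diamine surrogate of the same stereochemical sense would replace it without change to the plan.

Step 1
Reactants: 1 4-bromo-3-methoxyphenol; 2 3-methylbut-2-enal
Product: 5 6-bromo-7-methoxy-2,2-dimethyl-2H-chromene, via benzodioxaborin 3 (not isolated), via ortho-quinone methide 4 (not isolated)
Conditions: PhB(OH)2 (1 equiv), AcOH (cat.), toluene, reflux, Dean–Stark
Reagents that add atoms: none
Why: Phenylboronic acid-templated chromenylation of a phenol with an enal: boron ties the phenol oxygen to the aldehyde so that C–C bond formation occurs only ortho to the hydroxyl, at the unhindered position para to the methoxy group (3); thermal loss of the boronic acid gives 4, which closes ring B by oxa-6π electrocyclisation. The bromine is already in place, so the C3=C4 alkene never meets a brominating agent.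

Step 2
Reactants: 5 6-bromo-7-methoxy-2,2-dimethyl-2H-chromene; 6 bis(pinacolato)diboron
Product: 7 2-(7-methoxy-2,2-dimethyl-2H-chromen-6-yl)-4,4,5,5-tetramethyl-1,3,2-dioxaborolane
Conditions: PdCl2(dppf) (3 mol %), KOAc, 1,4-dioxane, 85 °C
Reagents that add atoms: none
Why: Miyaura borylation of an aryl bromide; the weak acetate base suppresses Suzuki homocoupling, and the 1,2-disubstituted alkene of ring B should not compete for the arylpalladium intermediate.

Step 3
Reactants: 8 ethanol; 9 N,N-diisopropylcarbamoyl chloride
Product: 10 ethyl N,N-diisopropylcarbamate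
Conditions: Et3N, DMAP (cat.), CH2Cl2, reflux
Reagents that add atoms: none
Why: Acylation of a primary alcohol by a carbamoyl chloride; the hindered diisopropylcarbamoyl group later directs α-lithiation and resists attack at its carbonyl.

Step 4
Reactants: 10 ethyl N,N-diisopropylcarbamate; 7 2-(7-methoxy-2,2-dimethyl-2H-chromen-6-yl)-4,4,5,5-tetramethyl-1,3,2-dioxaborolane
Product: 13 (S)-2-[1-(7-methoxy-2,2-dimethyl-2H-chromen-6-yl)ethyl]-4,4,5,5-tetramethyl-1,3,2-dioxaborolane, via lithiated carbamate 11 (not isolated), via lithium boronate complex 12 (not isolated)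
Conditions: sec-BuLi (1.25 equiv), (+)-sparteine (1.3 equiv), 10 (1.3 equiv), Et2O, −78 °C, 5 h; then 7 (1.0 equiv), −78 °C, 1 h; then MgBr2·OEt2, −78 °C → reflux
Reagents that add atoms: none
Why: This is a lithiation–borylation, the 1,2-metallate rearrangement of a boronate complex, in its known form for sparteine-lithiated O-alkyl carbamates and aryl pinacol boronates. sec-BuLi bound to (+)-sparteine and directed by the carbamate carbonyl removes the pro-R hydrogen of the OCH2 group and gives the configurationally stable (R)-organolithium 11. 11 adds to the boron of 7 with retention to give complex 12. On warming with MgBr2·OEt2 the aryl group migrates from boron to carbon anti to the departing carbamate, with inversion, forming the C6–CH bond and the S centre of 13; no ring closes. The new stereocentre is controlled only by the chiral diamine in the deprotonation and is passed on stereospecifically (retention, then inversion). The step needs a single insertion and migration of the aryl group; the electron-rich aryl group migrates readily, and the hindered secondary boronate 13 should not accept a second carbenoid. The carbamate is kept in excess over sec-BuLi so that no free alkyllithium meets C8–H or the boron of 7, and the ring B alkene is inert to all reagents. The stereocentre is made as a C–B centre under basic conditions, so the easily ionised benzylic position never meets acid.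

Step 5
Reactants: 13 (S)-2-[1-(7-methoxy-2,2-dimethyl-2H-chromen-6-yl)ethyl]-4,4,5,5-tetramethyl-1,3,2-dioxaborolane
Product: 14 (S)-1-(7-methoxy-2,2-dimethyl-2H-chromen-6-yl)ethanol
Conditions: H2O2 (30 % aq.), NaOH (2 M aq.), THF, 0 °C → rt
Reagents that add atoms: hydrogen peroxide, OO
Why: Oxidation of a secondary boronic ester by hydroperoxide, in which carbon shifts from boron to oxygen with retention, so S-13 should give S-14; the alkaline medium spares the acid-labile benzylic alcohol and the unactivated ring B alkene (purification on amine-washed silica).

Step 6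
Reactants: 15 2-bromo-5-methylphenol
Product: 16 1-bromo-2-(methoxymethoxy)-4-methylbenzene
Conditions: MOMCl, i-Pr2NEt, CH2Cl2, 0 °C → rt
Reagents that add atoms: chloromethyl methyl ether, COCCl
Why: O-Alkylation of a phenol to its methoxymethyl ether, a group that tolerates the ortho-Grignard reagent and stabilises it by chelation, which an ortho silyl ether would not do safely.

Step 7
Reactants: 16 1-bromo-2-(methoxymethoxy)-4-methylbenzene; 17 prop-2-yn-1-ol
Product: 20 (Z)-3-iodo-2-[2-(methoxymethoxy)-4-methylphenyl]prop-2-en-1-ol, via arylmagnesium bromide 18 (not isolated), via alkenylmagnesium alkoxide 19 (not isolated)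
Conditions: Mg, THF, 50 °C; then 17 (0.4 equiv), CuI (10 mol %), THF/Et2O, 0 °C → rt; then I2, −30 °C → 0 °C
Reagents that add atoms: iodine, II
Why: Copper-catalysed anti-carbomagnesiation of a propargylic alcohol followed by iodinolysis: one equivalent of 18 forms the magnesium alkoxide, a second delivers the aryl group to C2 while magnesium ends on C3, held cis to the CH2O group in a five-membered chelate (19). Iodine then replaces magnesium with retention, so iodine and CH2OH are cis (Z).

Step 8
Reactants: 20 (Z)-3-iodo-2-[2-(methoxymethoxy)-4-methylphenyl]prop-2-en-1-ol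
Product: 21 2-[(1Z)-3-hydroxy-1-iodoprop-1-en-2-yl]-5-methylphenol
Conditions: HCl (3 M aq., cat.), MeOH, 40 °C
Reagents that add atoms: none
Why: Acid-catalysed acetal exchange removes the aryl methoxymethyl ether; acid is used at this stage because the vinyl iodide and allylic alcohol tolerate it, whereas nothing after step 10 would.

Step 9
Reactants: 21 2-[(1Z)-3-hydroxy-1-iodoprop-1-en-2-yl]-5-methylphenol
Product: 22 triisopropyl{[(2Z)-3-iodo-2-{4-methyl-2-[(triisopropylsilyl)oxy]phenyl}prop-2-en-1-yl]oxy}silane
Conditions: TIPSOTf (2.5 equiv), 2,6-lutidine, CH2Cl2, 0 °C → rt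
Reagents that add atoms: triisopropylsilyl trifluoromethanesulfonate, CC(C)[Si](C(C)C)(C(C)C)OS(=O)(=O)C(F)(F)F
Why: Silylation of the phenol and the primary alcohol in one operation; the bulky triisopropylsilyl ethers should withstand carbonate base at 80 °C and are both removed by fluoride at the end.

Step 10
Reactants: 14 (S)-1-(7-methoxy-2,2-dimethyl-2H-chromen-6-yl)ethanol; 22 triisopropyl{[(2Z)-3-iodo-2-{4-methyl-2-[(triisopropylsilyl)oxy]phenyl}prop-2-en-1-yl]oxy}silane
Product: 23 triisopropyl{[(2Z)-3-[(1S)-1-(7-methoxy-2,2-dimethyl-2H-chromen-6-yl)ethoxy]-2-{4-methyl-2-[(triisopropylsilyl)oxy]phenyl}prop-2-en-1-yl]oxy}silane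
Conditions: CuI (10 mol %), 3,4,7,8-tetramethyl-1,10-phenanthroline (20 mol %), Cs2CO3, 22 (1.3 equiv), toluene, 80 °C
Reagents that add atoms: none
Why: Copper-catalysed Ullmann-type C–O coupling of a vinyl iodide with a secondary alcohol, which keeps the alkene geometry and does not touch the carbinol C–O bond, so Z-22 and S-14 should give (S,Z)-23. The vinyl iodide has no hydrogen on C2 and cannot eliminate to an alkyne, and the basic medium keeps the benzylic ether from ionising.

Step 11
Reactants: 23 triisopropyl{[(2Z)-3-[(1S)-1-(7-methoxy-2,2-dimethyl-2H-chromen-6-yl)ethoxy]-2-{4-methyl-2-[(triisopropylsilyl)oxy]phenyl}prop-2-en-1-yl]oxy}silane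
Product: 24 2-[(1Z)-3-hydroxy-1-[(1S)-1-(7-methoxy-2,2-dimethyl-2H-chromen-6-yl)ethoxy]prop-1-en-2-yl]-5-methylphenol
Conditions: Bu4NF (3 equiv), THF, 0 °C → rt; pH 7 phosphate buffer
Reagents that add atoms: none
Why: Fluoride cleavage of the aryl and primary alkyl silyl ethers under basic, non-acidic conditions that leave the enol ether, the benzylic ether and the chromene alkene intact; neither stereo-element is touched.

## Compound list

1 | 4-bromo-3-methoxyphenol | COc1cc(O)ccc1Br | starting material
2 | 3-methylbut-2-enal | CC(C)=CC=O | starting material
3 | 6-bromo-7-methoxy-4-(2-methylprop-1-en-1-yl)-2-phenyl-4H-1,3,2-benzodioxaborinine (racemic at C4) | COc1cc2OB(c3ccccc3)OC(C=C(C)C)c2cc1Br | intermediate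
4 | (6Z)-4-bromo-3-methoxy-6-(3-methylbut-2-en-1-ylidene)cyclohexa-2,4-dien-1-one | O=C1C=C(OC)C(Br)=C/C1=C/C=C(C)C | intermediate
5 | 6-bromo-7-methoxy-2,2-dimethyl-2H-chromene | COc1cc2c(cc1Br)C=CC(C)(C)O2 | intermediate
6 | bis(pinacolato)diboron | CC1(C)OB(OC1(C)C)B1OC(C)(C)C(C)(C)O1 | starting material
7 | 2-(7-methoxy-2,2-dimethyl-2H-chromen-6-yl)-4,4,5,5-tetramethyl-1,3,2-dioxaborolane | COc1cc2c(cc1B1OC(C)(C)C(C)(C)O1)C=CC(C)(C)O2 | intermediate
8 | ethanol | CCO | starting material
9 | N,N-diisopropylcarbamoyl chloride | CC(C)N(C(C)C)C(Cl)=O | starting material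
10 | ethyl N,N-diisopropylcarbamate | CCOC(=O)N(C(C)C)C(C)C | intermediate
11 | (R)-1-lithioethyl N,N-diisopropylcarbamate, as its (+)-sparteine complex | [Li][C@H](C)OC(=O)N(C(C)C)C(C)C | intermediate
12 | lithium [(1R)-1-(N,N-diisopropylcarbamoyloxy)ethyl](7-methoxy-2,2-dimethyl-2H-chromen-6-yl)(pinacolato)borate | COc1cc2c(cc1[B-]1([C@H](C)OC(=O)N(C(C)C)C(C)C)OC(C)(C)C(C)(C)O1)C=CC(C)(C)O2.[Li+] | intermediate
13 | (S)-2-[1-(7-methoxy-2,2-dimethyl-2H-chromen-6-yl)ethyl]-4,4,5,5-tetramethyl-1,3,2-dioxaborolane | COc1cc2c(cc1[C@H](C)B1OC(C)(C)C(C)(C)O1)C=CC(C)(C)O2 | intermediate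
14 | (S)-1-(7-methoxy-2,2-dimethyl-2H-chromen-6-yl)ethanol | COc1cc2c(cc1[C@H](C)O)C=CC(C)(C)O2 | intermediate
15 | 2-bromo-5-methylphenol | Cc1ccc(Br)c(O)c1 | starting material
16 | 1-bromo-2-(methoxymethoxy)-4-methylbenzene | COCOc1cc(C)ccc1Br | intermediate
17 | prop-2-yn-1-ol | C#CCO | starting material
18 | [2-(methoxymethoxy)-4-methylphenyl]magnesium bromide | COCOc1cc(C)ccc1[Mg]Br | intermediate
19 | bromomagnesium (Z)-3-(bromomagnesio)-2-[2-(methoxymethoxy)-4-methylphenyl]prop-2-en-1-olate | Br[Mg]/C=C(\CO[Mg]Br)c1ccc(C)cc1OCOC | intermediate
20 | (Z)-3-iodo-2-[2-(methoxymethoxy)-4-methylphenyl]prop-2-en-1-ol | I/C=C(\CO)c1ccc(C)cc1OCOC | intermediate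
21 | 2-[(1Z)-3-hydroxy-1-iodoprop-1-en-2-yl]-5-methylphenol | I/C=C(\CO)c1ccc(C)cc1O | intermediate
22 | triisopropyl{[(2Z)-3-iodo-2-{4-methyl-2-[(triisopropylsilyl)oxy]phenyl}prop-2-en-1-yl]oxy}silane | I/C=C(\CO[Si](C(C)C)(C(C)C)C(C)C)c1ccc(C)cc1O[Si](C(C)C)(C(C)C)C(C)C | intermediate
23 | triisopropyl{[(2Z)-3-[(1S)-1-(7-methoxy-2,2-dimethyl-2H-chromen-6-yl)ethoxy]-2-{4-methyl-2-[(triisopropylsilyl)oxy]phenyl}prop-2-en-1-yl]oxy}silane | COc1cc2c(cc1[C@H](C)O/C=C(\CO[Si](C(C)C)(C(C)C)C(C)C)c1ccc(C)cc1O[Si](C(C)C)(C(C)C)C(C)C)C=CC(C)(C)O2 | intermediate
24 | 2-[(1Z)-3-hydroxy-1-[(1S)-1-(7-methoxy-2,2-dimethyl-2H-chromen-6-yl)ethoxy]prop-1-en-2-yl]-5-methylphenol (CNP0279099.1) | COc1cc2c(cc1[C@H](C)O/C=C(\CO)c1ccc(C)cc1O)C=CC(C)(C)O2 | target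

## Step count and risks

Total: 11 steps. Longest linear sequence: 6 steps (steps 1, 2, 4, 5, 10, 11; the branch through steps 6 to 9 is equally long).

Step 4 (key step). The ortho-methoxy boronate 7 is hindered, so boronate complex formation may be slow or reversible and the aryl shift sluggish. The consequences would be incomplete conversion and loss of enantiopurity through dissociation of 12. Fallback: from 5, bromine–lithium exchange (n-BuLi, THF, −78 °C) and acylation with N-methoxy-N-methylacetamide would give 1-(7-methoxy-2,2-dimethyl-2H-chromen-6-yl)ethan-1-one F1. Asymmetric transfer hydrogenation of F1 with RuCl[(S,S)-TsDPEN](p-cymene) and HCO2Na in water/methanol would give the S alcohol and rejoin the route at 14, bypassing steps 2 to 5.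

Step 10. C–O bond formation between the hindered secondary benzylic alkoxide and the trisubstituted vinyl iodide may be slow. Protodeiodination, oxidation of the copper alkoxide, or base-induced loss of the aryl silyl group could then compete. Fallback: the enol ether would be made by C–C coupling on a preformed ether.
- From 14, O-alkylation with 2-chloro-N-methoxy-N-methylacetamide (NaH, THF) would give (S)-N-methoxy-2-[1-(7-methoxy-2,2-dimethyl-2H-chromen-6-yl)ethoxy]-N-methylacetamide F2.
- From 15, silylation (TIPSCl, imidazole, DMF) would give (2-bromo-5-methylphenoxy)triisopropylsilane F3. Its aryllithium (n-BuLi, THF, −78 °C) would add to F2 to give (S)-2-[1-(7-methoxy-2,2-dimethyl-2H-chromen-6-yl)ethoxy]-1-[4-methyl-2-(triisopropylsilyloxy)phenyl]ethan-1-one F4.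
- Deprotonation with KN(SiMe3)2 at −78 °C, with potassium chelated between the ether and enolate oxygens, and trapping with PhNTf2 would give (Z)-2-[(S)-1-(7-methoxy-2,2-dimethyl-2H-chromen-6-yl)ethoxy]-1-[4-methyl-2-(triisopropylsilyloxy)phenyl]vinyl trifluoromethanesulfonate F5.
- Stille coupling with Bu3SnCH2OH (Pd(PPh3)4, LiCl, THF, reflux) would give (S,Z)-3-[1-(7-methoxy-2,2-dimethyl-2H-chromen-6-yl)ethoxy]-2-[4-methyl-2-(triisopropylsilyloxy)phenyl]prop-2-en-1-ol F6.
- Bu4NF would then rejoin the route at 24; steps 6 to 10 would not be needed.

Step 7. Carbometalation by the hindered ortho-alkoxy aryl Grignard reagent may be slow, so that deprotonation of the alkyne terminus, biaryl formation or regiochemically mixed addition take over. Fallback: from 16, the Grignard reagent 18 would be quenched with iodine to give 1-iodo-2-(methoxymethoxy)-4-methylbenzene F7. Reductive Heck hydroarylation of 3-(trimethylsilyl)prop-2-yn-1-ol with F7 (Pd(OAc)2, PPh3, HCO2H, Et3N, DMF, 60 °C) delivers aryl and hydrogen syn, with the aryl group away from silicon. It would give (Z)-2-[2-(methoxymethoxy)-4-methylphenyl]-3-(trimethylsilyl)prop-2-en-1-ol F8. Iododesilylation with N-iodosuccinimide in MeCN, with retention, would rejoin the route at 20.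

Step 1. The bromine lowers the nucleophilicity of the phenol ring, so ortho-condensation may be slow and self-condensation of the enal may consume 2. Fallback: from 1, O-alkylation with 3-chloro-3-methylbut-1-yne (K2CO3, KI, acetone, reflux) would give 1-bromo-2-methoxy-4-[(2-methylbut-3-yn-2-yl)oxy]benzene F9. Heating F9 in N,N-diethylaniline at about 190 °C would bring about aromatic Claisen rearrangement, 1,5-hydrogen shift and oxa-6π closure, rejoining the route at 5.

## Further compounds

F1 | step 4 | 1-(7-methoxy-2,2-dimethyl-2H-chromen-6-yl)ethan-1-one | COc1cc2c(cc1C(C)=O)C=CC(C)(C)O2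
F2 | step 10 | (S)-N-methoxy-2-[1-(7-methoxy-2,2-dimethyl-2H-chromen-6-yl)ethoxy]-N-methylacetamide | COc1cc2c(cc1[C@H](C)OCC(=O)N(C)OC)C=CC(C)(C)O2
F3 | step 10 | (2-bromo-5-methylphenoxy)triisopropylsilane | Cc1ccc(Br)c(O[Si](C(C)C)(C(C)C)C(C)C)c1
F4 | step 10 | (S)-2-[1-(7-methoxy-2,2-dimethyl-2H-chromen-6-yl)ethoxy]-1-[4-methyl-2-(triisopropylsilyloxy)phenyl]ethan-1-one | COc1cc2c(cc1[C@H](C)OCC(=O)c1ccc(C)cc1O[Si](C(C)C)(C(C)C)C(C)C)C=CC(C)(C)O2
F5 | step 10 | (Z)-2-[(S)-1-(7-methoxy-2,2-dimethyl-2H-chromen-6-yl)ethoxy]-1-[4-methyl-2-(triisopropylsilyloxy)phenyl]vinyl trifluoromethanesulfonate | COc1cc2c(cc1[C@H](C)O/C=C(\OS(=O)(=O)C(F)(F)F)c1ccc(C)cc1O[Si](C(C)C)(C(C)C)C(C)C)C=CC(C)(C)O2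
F6 | step 10 | (S,Z)-3-[1-(7-methoxy-2,2-dimethyl-2H-chromen-6-yl)ethoxy]-2-[4-methyl-2-(triisopropylsilyloxy)phenyl]prop-2-en-1-ol | COc1cc2c(cc1[C@H](C)O/C=C(\CO)c1ccc(C)cc1O[Si](C(C)C)(C(C)C)C(C)C)C=CC(C)(C)O2
F7 | step 7 | 1-iodo-2-(methoxymethoxy)-4-methylbenzene | COCOc1cc(C)ccc1I
F8 | step 7 | (Z)-2-[2-(methoxymethoxy)-4-methylphenyl]-3-(trimethylsilyl)prop-2-en-1-ol | C[Si](C)(C)/C=C(\CO)c1ccc(C)cc1OCOC
F9 | step 1 | 1-bromo-2-methoxy-4-[(2-methylbut-3-yn-2-yl)oxy]benzene | COc1cc(OC(C)(C)C#C)ccc1Br
A1 | alternative 1 | (S)-4-[1-(tert-butyldimethylsilyloxy)ethyl]-3-methoxyphenol | COc1cc(O)ccc1[C@H](C)O[Si](C)(C)C(C)(C)C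
A2 | alternative 1 | (S)-5-(tert-butyldimethylsilyloxy)-4-diazohex-1-en-3-one | C=CC(=O)C(=[N+]=[N-])[C@H](C)O[Si](C)(C)C(C)(C)C
A3 | alternative 1 | methoxyacetylene | COC#C
A4 | alternative 2 | (S,Z)-3-[1-(7-methoxy-2,2-dimethyl-2H-chromen-6-yl)ethoxy]-2-[2-(tert-butyldimethylsilyloxy)-4-methylphenyl]prop-2-en-1-ol | COc1cc2c(cc1[C@H](C)O/C=C(\CO)c1ccc(C)cc1O[Si](C)(C)C(C)(C)C)C=CC(C)(C)O2
A5 | alternative 2 | (Z)-2-[(S)-1-(7-methoxy-2,2-dimethyl-2H-chromen-6-yl)ethoxy]-1-[2-(tert-butyldimethylsilyloxy)-4-methylphenyl]vinyl trifluoromethanesulfonate | COc1cc2c(cc1[C@H](C)O/C=C(\OS(=O)(=O)C(F)(F)F)c1ccc(C)cc1O[Si](C)(C)C(C)(C)C)C=CC(C)(C)O2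
A6 | alternative 2 | (tributylstannyl)methanol | CCCC[Sn](CCCC)(CCCC)CO
A7 | alternative 3 | (S)-1-(7-methoxy-2,2-dimethyl-2H-chromen-6-yl)ethanol | COc1cc2c(cc1[C@H](C)O)C=CC(C)(C)O2
A8 | alternative 3 | 7-methoxy-2,2-dimethyl-2H-chromene-6-carbaldehyde | COc1cc2c(cc1C=O)C=CC(C)(C)O2
A9 | alternative 3 | dimethylzinc | C[Zn]C
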